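**Strategy.** Ring atoms are O1, C2 (bearing CHBr2, C1′), C3 (methyl), C4, C5 and C6. The side chain is C7(Me)(Cl)–C8H2Cl. The plan cuts O1–C6 and C7–Cl together. An ether oxygen on C6 beside a chlorinated, hydrogen-free C7 that adjoins C8 is the pattern left when an alcohol adds to the β-carbon of an enal and the resulting enamine is chlorinated. One aminocatalytic operation therefore closes the dihydropyran ring, makes both bonds, and sets C6 and the quaternary C7. The precursor is an acyclic (S)-dibromomethyl carbinol whose (Z)-C3=C4 alkene holds the hydroxyl close to an (E)-α-methyl enal. Reduction at C8 and chloride displacement finish the target.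

Key step: step 7

The sense of induction of two catalysts is not asserted. A first run shows which oxazaborolidine enantiomer gives the drawn configuration in step 5 and which amine pseudoenantiomer is matched to (S)-C2 in step 7.

Design remark: the C8 carbonyl is introduced last before the cascade. C5 is therefore never flanked by two carbonyl-conjugated alkenes, no base or hydride meets the finished hydroxy enal, and no protecting group is needed.

**Step 1**
Reactants: 1 (2Z)-3-iodo-2-methylprop-2-en-1-ol; 2 allyltributylstannane
Product: 3 (2Z)-2-methylhexa-2,5-dien-1-ol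
Conditions: Pd2(dba)3 (2.5 mol %), AsPh3 (10 mol %), NMP, rt to 40 °C
Reagents that add atoms: none
Why: Stille coupling: zerovalent palladium inserts into the C–I bond and the allyl group is transferred from tin with retention of the (Z) geometry, the free hydroxyl is tolerated, and an unsubstituted allyl group raises no α/γ question.

**Step 2**
Reactants: 3 (2Z)-2-methylhexa-2,5-dien-1-ol
Product: 4 (2Z)-2-methylhexa-2,5-dienal
Conditions: activated MnO2 (excess), CH2Cl2, rt; filtered and used at once
Reagents that add atoms: none
Why: Allylic alcohol oxidation with MnO2 is heterogeneous and neutral, so the isomerisation-prone (Z)-enal and the skipped diene should survive, and the volatile aldehyde is carried on directly as a concentrated solution.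

**Step 3**
Reactants: 4 (2Z)-2-methylhexa-2,5-dienal; 5 dibromomethane
Product: 6 rac-(3Z)-1,1-dibromo-3-methylhepta-3,6-dien-2-ol
Conditions: LiN(i-Pr)2, CH2Br2, THF, −90 °C, 10 min; then 4; AcOH/THF quench at −90 °C
Reagents that add atoms: none
Why: Carbonyl 1,2-addition of a lithium carbenoid: preformed dibromomethyllithium should add to the aldehyde faster than it removes the doubly allylic C5 proton at −90 °C, the cold acid quench stops the alkoxide from closing onto a C–Br bond, and C2 is deliberately made racemic here.

**Step 4**
Reactants: 6 rac-(3Z)-1,1-dibromo-3-methylhepta-3,6-dien-2-ol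
Product: 7 (3Z)-1,1-dibromo-3-methylhepta-3,6-dien-2-one
Conditions: Dess–Martin periodinane, CH2Cl2, 0 °C to rt
Reagents that add atoms: none
Why: Dess–Martin oxidation handles electron-poor secondary carbinols under non-basic conditions, which a CHBr2 ketone with an acidic γ-position requires.

**Step 5**
Reactants: 7 (3Z)-1,1-dibromo-3-methylhepta-3,6-dien-2-one
Product: 8 (2S,3Z)-1,1-dibromo-3-methylhepta-3,6-dien-2-ol
Conditions: 2-methyl-CBS-oxazaborolidine [1-methyl-3,3-diphenyltetrahydro-1H,3H-pyrrolo[1,2-c][1,3,2]oxazaborole] (20 mol %) of the handedness that delivers (S)-C2, catecholborane, toluene, −78 °C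
Reagents that add atoms: none
Why: Corey–Bakshi–Shibata reduction: as in the reduction of trihalomethyl ketones the halogenated carbon is expected to act as the large group, so the appropriate catalyst enantiomer should deliver hydride to the Re face of C2 and give (S)-C2, while catecholborane at −78 °C neither hydroborates the alkenes nor reduces in the 1,4-sense.

**Step 6**
Reactants: 8 (2S,3Z)-1,1-dibromo-3-methylhepta-3,6-dien-2-ol; 9 methacrolein
Product: 10 (2E,5Z,7S)-8,8-dibromo-7-hydroxy-2,6-dimethylocta-2,5-dienal
Conditions: second-generation Hoveyda–Grubbs catalyst, RuCl2(H2IMes)(=CH–C6H4-2-O-i-Pr) (5 mol %), methacrolein (excess), 1,4-benzoquinone (10 mol %), CH2Cl2, 40 °C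
Reagents that add atoms: none
Why: Olefin cross-metathesis of a monosubstituted alkene with a 1,1-disubstituted electron-poor partner gives the thermodynamically preferred (E)-2-methyl enal, the hindered trisubstituted C3=C4 bond stays out of the reaction, and benzoquinone suppresses ruthenium hydride migration of the skipped diene.

**Step 7**
Reactants: 10 (2E,5Z,7S)-8,8-dibromo-7-hydroxy-2,6-dimethylocta-2,5-dienal
Product: 13 (2R)-2-chloro-2-[(2S,6S)-6-(dibromomethyl)-5-methyl-3,6-dihydro-2H-pyran-2-yl]propanal, via iminium ion 11 (not isolated), via cyclised enamine 12 (not isolated)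
Conditions: 9-amino(9-deoxy)epi-dihydroquinidine or -dihydroquinine (20 mol %, the one pseudoenantiomer that delivers 13), CF3CO2H (40 mol %), NCS (1.2 equiv, added slowly in portions), CHCl3, 0 °C
Reagents that add atoms: N-chlorosuccinimide, O=C1CCC(=O)N1Cl; 9-amino(9-deoxy)epi-dihydroquinidine or -dihydroquinine (atoms in 11 and 12 only), COC1=CC2=C(C=CN=C2C=C1)C(C3CC4CCN3CC4CC)N
Why: Proposed new method: the primary amine salt condenses with the hindered α-methyl enal of 10 to iminium ion 11, the C2 hydroxyl, assisted by the quinuclidine nitrogen as general base, adds to C6, and enamine 12, whose nucleophilic carbon C7 bears no hydrogen, picks up Cl+ from NCS before hydrolysis releases 13 and the amine. The closest known reaction types are the primary-amine iminium–enamine cascades of α-branched enals (sulfur or carbon nucleophile, then an azodicarboxylate), the amine-catalysed epoxidation of α-branched enals and the aminocatalytic α-chlorination of aldehydes with NCS, but an alcohol donor paired with chlorination to a quaternary C–Cl centre has not been shown. The single ring formed (O1, C2, C3, C4, C5, C6) closes 6-exo-trig, and the (Z)-C3=C4 bond favours this because it already places O1 and C6 on the same side of the alkene. C6 (S) is fixed by the catalyst, which should leave the Si face of C6 in 11 open, and the substrate helps, since allylic 1,2-strain between the C3 methyl and CHBr2 pushes CHBr2 pseudoaxial in the half-chair transition state and the iminium arm equatorial, which is the 2,6-trans array. C7 (R) is fixed when the (E)-enamine, its C6–C7 rotamer held by allylic 1,3-strain, is chlorinated on the face the catalyst leaves free, a net syn addition of O and Cl across the (E)-C6=C7 bond, and the centre is locked afterwards for want of an α-hydrogen. The step needs chlorination at C7 to win over attack of NCS on C3=C4 and over loss of a C5 proton from 11 to a conjugated trienamine; the ring alkene is deactivated by its allylic oxygen and the CHBr2 group, the closure is intramolecular, and adduct that is merely protonated at C7 can re-enter as 12, so a weakly basic counter-ion, 0 °C and slow NCS addition should suffice.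

**Step 8**
Reactants: 13 (2R)-2-chloro-2-[(2S,6S)-6-(dibromomethyl)-5-methyl-3,6-dihydro-2H-pyran-2-yl]propanal
Product: 14 (2S)-2-chloro-2-[(2S,6S)-6-(dibromomethyl)-5-methyl-3,6-dihydro-2H-pyran-2-yl]propan-1-ol
Conditions: NaBH4, MeOH/CH2Cl2, −40 to −20 °C; pH 7 buffer quench
Reagents that add atoms: none
Why: Borohydride reduction of an α-chloro aldehyde to the chlorohydrin is routine, low temperature and a neutral quench prevent epoxide closure, and no stereocentre is touched (the C7 descriptor changes to S only because CH2OH ranks below C6).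

**Step 9**
Reactants: 14 (2S)-2-chloro-2-[(2S,6S)-6-(dibromomethyl)-5-methyl-3,6-dihydro-2H-pyran-2-yl]propan-1-ol
Product: 16 (2S,6S)-6-(dibromomethyl)-2-[(2R)-1,2-dichloropropan-2-yl]-5-methyl-3,6-dihydro-2H-pyran, via primary triflate 15 (not isolated)
Conditions: Tf2O, 2,6-lutidine, CH2Cl2, −78 °C; then n-Bu4NCl (5 equiv), −78 °C to rt
Reagents that add atoms: tetrabutylammonium chloride, CCCC[N+](CCCC)(CCCC)CCCC.[Cl-]; triflic anhydride (atoms in 15 only), O=S(=O)(OS(=O)(=O)C(F)(F)F)C(F)(F)F
Why: Sulfonate displacement (SN2): a primary triflate is reactive enough for chloride to attack the neopentyl-type C8 at or below room temperature, C7 has no hydrogen so elimination is impossible, and a high chloride concentration in a poorly ionising, non-nucleophilic solvent should keep neighbouring-chlorine participation, the only path that could scramble C7, out of play.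

**Compound list**
1 | (2Z)-3-iodo-2-methylprop-2-en-1-ol | OC/C(C)=C\I | starting material
2 | allyltributylstannane | C=CC[Sn](CCCC)(CCCC)CCCC | starting material
3 | (2Z)-2-methylhexa-2,5-dien-1-ol | OC/C(C)=C\CC=C | intermediate
4 | (2Z)-2-methylhexa-2,5-dienal | O=C/C(C)=C\CC=C | intermediate
5 | dibromomethane | BrCBr | starting material
6 | rac-(3Z)-1,1-dibromo-3-methylhepta-3,6-dien-2-ol | BrC(Br)C(O)/C(C)=C\CC=C | intermediate
7 | (3Z)-1,1-dibromo-3-methylhepta-3,6-dien-2-one | BrC(Br)C(=O)/C(C)=C\CC=C | intermediate
8 | (2S,3Z)-1,1-dibromo-3-methylhepta-3,6-dien-2-ol | BrC(Br)[C@@H](O)/C(C)=C\CC=C | intermediate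
9 | methacrolein (2-methylprop-2-enal) | C=C(C)C=O | starting material
10 | (2E,5Z,7S)-8,8-dibromo-7-hydroxy-2,6-dimethylocta-2,5-dienal | BrC(Br)[C@@H](O)/C(C)=C\C/C=C(C)/C=O | intermediate
11 | iminium ion from 10 and 9-amino(9-deoxy)epi-dihydroquinidine or -dihydroquinine (cation, trifluoroacetate counter-ion; the structures of 11, 12 and the free catalyst do not show the hand of the amine) | COC1=CC2=C(C=CN=C2C=C1)C(C3CC4CCN3CC4CC)/[NH+]=C/C(C)=C/C/C=C(C)\[C@H](O)C(Br)Br | intermediate
12 | (E)-enamine of the cyclised (2S,6S)-dihydropyranyl propanal with the same amine | COC1=CC2=C(C=CN=C2C=C1)C(C3CC4CCN3CC4CC)N/C=C(C)/[C@@H]5CC=C(C)[C@@H](C(Br)Br)O5 | intermediate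
13 | (2R)-2-chloro-2-[(2S,6S)-6-(dibromomethyl)-5-methyl-3,6-dihydro-2H-pyran-2-yl]propanal | CC1=CC[C@@H]([C@@](C)(Cl)C=O)O[C@@H]1C(Br)Br | intermediate
14 | (2S)-2-chloro-2-[(2S,6S)-6-(dibromomethyl)-5-methyl-3,6-dihydro-2H-pyran-2-yl]propan-1-ol | CC1=CC[C@@H]([C@@](C)(Cl)CO)O[C@@H]1C(Br)Br | intermediate
15 | (2S)-2-chloro-2-[(2S,6S)-6-(dibromomethyl)-5-methyl-3,6-dihydro-2H-pyran-2-yl]propyl trifluoromethanesulfonate | CC1=CC[C@@H]([C@@](C)(Cl)COS(=O)(=O)C(F)(F)F)O[C@@H]1C(Br)Br | intermediate
16 | (2S,6S)-6-(dibromomethyl)-2-[(2R)-1,2-dichloropropan-2-yl]-5-methyl-3,6-dihydro-2H-pyran | CC1=CC[C@@H]([C@@](C)(Cl)CCl)O[C@@H]1C(Br)Br | target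

Total step count: 9. Longest linear sequence: 9 (fully linear, no protecting groups).

**Steps most likely to fail**

**First, step 7.**
- What may go wrong:
  - Loss of a C5 proton from the iminium ion may outrun ring closure, so that chlorination or reprotonation occurs away from C7.
  - The amine may be consumed by N-chlorination.
  - Facial control at C6 or C7 may be insufficient.
- The fallback uses known reactions only. It sets out from 8 and returns at 13.
- Cross-metathesis of 8 with methyl 2-methylallyl carbonate (second-generation Hoveyda–Grubbs catalyst, CH2Cl2, 40 °C) should give methyl (2E,5Z,7S)-8,8-dibromo-7-hydroxy-2,6-dimethylocta-2,5-dien-1-yl carbonate F1.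
- A Tsuji–Trost allylic etherification (Pd2(dba)3·CHCl3, DACH-phenyl Trost ligand, CH2Cl2, rt) then forms the same O1–C6 bond through a π-allyl complex of divalent palladium. It gives (2S,6S)-6-(dibromomethyl)-5-methyl-2-(prop-1-en-2-yl)-3,6-dihydro-2H-pyran F2. The ligand enantiomer is chosen for 2,6-trans closure.
- 9-BBN selects the 1,1-disubstituted alkene over the ring alkene. Followed by NaBO3·4H2O, it gives 2-[(2S,6S)-6-(dibromomethyl)-5-methyl-3,6-dihydro-2H-pyran-2-yl]propan-1-ol F3 as both C7 epimers.
- Dess–Martin oxidation gives 2-[(2S,6S)-6-(dibromomethyl)-5-methyl-3,6-dihydro-2H-pyran-2-yl]propanal F4.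
- The separate, established aminocatalytic α-chlorination of an α-branched aldehyde (chiral primary amine salt, NCS) funnels both epimers through one enamine to 13. Any minor C7 epimer is removed by chromatography.

**Second, step 5.**
- What may go wrong: facial selectivity may be low, because CHBr2 and the twisted trisubstituted alkenyl group compete for the role of the large substituent.
- The fallback replaces asymmetric reduction by resolution. It sets out from 6 and returns at 8, so steps 4 and 5 become unnecessary.
- Esterification of racemic 6 with (S)-O-methylmandelic acid (N,N′-dicyclohexylcarbodiimide, catalytic DMAP, CH2Cl2) gives two diastereomers: (2S,3Z)-1,1-dibromo-3-methylhepta-3,6-dien-2-yl (2S)-2-methoxy-2-phenylacetate F5 and (2R,3Z)-1,1-dibromo-3-methylhepta-3,6-dien-2-yl (2S)-2-methoxy-2-phenylacetate F6.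
- The two esters are separated by chromatography and assigned by the aryl shielding model.
- Cleavage of F5 with i-Bu2AlH in CH2Cl2 at −78 °C releases 8 without basic conditions.

**Third, step 9.**
- What may go wrong: displacement at the neopentyl-type C8 may be slow enough for neighbouring-chlorine participation (erosion at C7), or for bromide–chloride exchange at C1′ by the excess chloride.
- The fallback gives up the sulfonate and the external chloride for an Appel reaction. It sets out from 14 and returns at 16.
- PPh3 and CCl4 in MeCN at 60 °C convert 14 into {(2S)-2-chloro-2-[(2S,6S)-6-(dibromomethyl)-5-methyl-3,6-dihydro-2H-pyran-2-yl]propoxy}triphenylphosphonium chloride F7. Its own counter-ion attacks C8 within the ion pair.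
- This reaction type converts neopentyl alcohol itself without rearrangement and needs no excess of free chloride.

**Further compounds**
F1 | step 7 | methyl (2E,5Z,7S)-8,8-dibromo-7-hydroxy-2,6-dimethylocta-2,5-dien-1-yl carbonate | BrC(Br)[C@@H](O)/C(C)=C\C/C=C(C)/COC(=O)OC
F2 | step 7 | (2S,6S)-6-(dibromomethyl)-5-methyl-2-(prop-1-en-2-yl)-3,6-dihydro-2H-pyran | CC1=CC[C@@H](C(C)=C)O[C@@H]1C(Br)Br
F3 | step 7 | 2-[(2S,6S)-6-(dibromomethyl)-5-methyl-3,6-dihydro-2H-pyran-2-yl]propan-1-ol | CC1=CC[C@@H](C(C)CO)O[C@@H]1C(Br)Br
F4 | step 7 | 2-[(2S,6S)-6-(dibromomethyl)-5-methyl-3,6-dihydro-2H-pyran-2-yl]propanal | CC1=CC[C@@H](C(C)C=O)O[C@@H]1C(Br)Br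
F5 | step 5 | (2S,3Z)-1,1-dibromo-3-methylhepta-3,6-dien-2-yl (2S)-2-methoxy-2-phenylacetate | BrC(Br)[C@@H](OC(=O)[C@@H](OC)c1ccccc1)/C(C)=C\CC=C
F6 | step 5 | (2R,3Z)-1,1-dibromo-3-methylhepta-3,6-dien-2-yl (2S)-2-methoxy-2-phenylacetate | BrC(Br)[C@H](OC(=O)[C@@H](OC)c1ccccc1)/C(C)=C\CC=C
F7 | step 9 | {(2S)-2-chloro-2-[(2S,6S)-6-(dibromomethyl)-5-methyl-3,6-dihydro-2H-pyran-2-yl]propoxy}triphenylphosphonium chloride | CC1=CC[C@@H]([C@@](C)(Cl)CO[P+](c2ccccc2)(c2ccccc2)c2ccccc2)O[C@@H]1C(Br)Br.[Cl-]
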